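**Plan**

- Cuts: O1–C2 and C2–C3 of both pyranone rings (flavone 1 to a ring A acetophenone plus 4-methoxybenzoyl chloride; flavone 2 to a methyl 4-aryloxybenzoate plus 2',6'-dihydroxy-4'-methoxyacetophenone), then the acetyl C–C bond on ring A, then C3'–C4' and C5'–C6' of ring B of flavone 2.
- Enabling feature: ring B of flavone 2 is a para-disubstituted benzene with the ether oxygen on C4' and the carboxyl-level carbon C2 on C1', the pattern that an aryl ethynyl ether and methyl coumalate give after loss of CO2. The oxygen's other partner, C8 of flavone 1, sits between C7–O and C8a–O and is a poor site for aryl–oxygen coupling, so the O–C4' bond is made on a two-carbon unit before ring B exists.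
- Forward order: Baeyer–Villiger route to 2,6-bis(benzyloxy)-4-methoxyphenol, O-dichlorovinylation and elimination to the ynol ether, ring B of flavone 2 by cycloaddition, acetylation of ring A, ring C of flavone 1, ring C of flavone 2, final 5-O-demethylation.
- Protecting groups decide 8-aryloxy against 6-aryloxy: the oxygen that ends as 5-OH of flavone 1 stays a methyl ether until the last step, and the two oxygens beside the ether are benzyl ethers removed together, so only the phenol next to the diaryl ether can close ring C.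
- Stereochemistry: the target has no stereocentre and no stereogenic double bond; the E dichlorovinyl ether and the racemic bicyclic lactone lose their stereo elements in the bond changes that follow.

Key step: step 6

Assumption: 2',6'-dihydroxy-4'-methoxyacetophenone, trichloroethylene, methyl coumalate and 4-methoxybenzoyl chloride are bought; the organolithium species and the bicyclic lactone are transient and drawn as monomeric, racemic structures.

**Route**

Step 1
Reactants: 1 2',6'-dihydroxy-4'-methoxyacetophenone
Product: 2 2',6'-bis(benzyloxy)-4'-methoxyacetophenone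
Conditions: BnBr (2.5 equiv), K2CO3, Bu4NI (cat.), DMF, 70 °C
Reagents that add atoms: benzyl bromide, BrCc1ccccc1
Why: Williamson etherification; the two chelated ortho phenols of a 2,6-dihydroxyacetophenone need warming and excess benzyl bromide but should both be benzylated, as in the usual perbenzylation of phloroacetophenones.

Step 2
Reactants: 2 2',6'-bis(benzyloxy)-4'-methoxyacetophenone
Product: 3 2,6-bis(benzyloxy)-4-methoxyphenyl acetate
Conditions: mCPBA, CH2Cl2, 0 °C to rt
Reagents that add atoms: mCPBA, O=C(OO)c1cccc(Cl)c1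
Why: Baeyer–Villiger oxidation, in which the twisted, electron-rich trialkoxyphenyl group migrates in preference to methyl and the benzyl and methyl ethers are inert to the peracid.

Step 3
Reactants: 3 2,6-bis(benzyloxy)-4-methoxyphenyl acetate
Product: 4 2,6-bis(benzyloxy)-4-methoxyphenol
Conditions: K2CO3 (cat.), MeOH, rt, argon
Reagents that add atoms: none
Why: Base-catalysed transesterification of an aryl acetate, fast because the phenoxide is a good leaving group, with nothing else in the molecule affected.

Step 4
Reactants: 4 2,6-bis(benzyloxy)-4-methoxyphenol; 5 trichloroethylene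
Product: 6 1,3-bis(benzyloxy)-2-{[(E)-1,2-dichloroethenyl]oxy}-5-methoxybenzene
Conditions: K2CO3, DMF, 70 °C
Reagents that add atoms: none
Why: Base-mediated O-dichlorovinylation (elimination of HCl from trichloroethylene to dichloroacetylene, then anti addition of the phenoxide, which sets the E geometry); the oxygen bonds to a slim two-carbon electrophile, so the two ortho benzyloxy groups should hinder far less than in an aryl–oxygen coupling.

Step 5
Reactants: 6 1,3-bis(benzyloxy)-2-{[(E)-1,2-dichloroethenyl]oxy}-5-methoxybenzene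
Product: 9 1,3-bis(benzyloxy)-2-(ethynyloxy)-5-methoxybenzene, via chloroethynyl ether 7 (not isolated), via lithium acetylide 8 (not isolated)
Conditions: n-BuLi (2.2 equiv), THF, −78 to −40 °C; then H2O, −78 °C; cold, base-washed work-up, used at once in step 6
Reagents that add atoms: none
Why: The established dichlorovinyl ether to ynol ether elimination, in which n-BuLi removes the vinyl proton, chloride leaves to give 7, a second equivalent performs lithium–chlorine exchange to 8 and water protonates it, all faster at −78 °C than benzylic or ring lithiation.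

Step 6
Reactants: 9 1,3-bis(benzyloxy)-2-(ethynyloxy)-5-methoxybenzene; 10 methyl coumalate
Product: 12 methyl 4-[2,6-bis(benzyloxy)-4-methoxyphenoxy]benzoate, via bicyclic lactone 11 (not isolated)
Conditions: 10 (1.5 equiv), toluene, 110 °C, sealed tube, argon
Reagents that add atoms: none
Why: Inverse-electron-demand Diels–Alder reaction in which the electron-poor diene C3=C4–C5=C6 of pyranone 10 adds across the electron-rich triple bond of 9 in a concerted but asynchronous [4+2] step to give the 2-oxabicyclo[2.2.2]octadienone 11, which at the same temperature extrudes CO2 by retro-[4+2] cleavage and so becomes a benzene without any oxidant. The closest known reaction type is the benzannulation of methyl coumalate and other 2-pyranones with ynamines, alkoxyalkynes and ketene acetals to para-substituted benzoates. The one ring formed, ring B of flavone 2, is closed by intermolecular [4+2] cycloaddition, four carbons (C3', C2', C1', C6') coming from the pyranone and two (C4', C5') from the alkyne, with C3'–C4' and C5'–C6' as the new bonds. No stereocentre remains, because the two bridgehead centres of 11 vanish when CO2 leaves. The step needs para orientation, and polarity should secure it: the terminal, nucleophilic carbon of the ynol ether bonds first to C6 of the coumalate, the terminus conjugated to both carbonyl groups and hence the most electrophilic, so the oxygen-bearing carbon must join C3 and the ether ends para to the ester. It also needs the ynol ether to outlast the heating, which an aryl ether should do because it has no C–H bond beta to oxygen for retro-ene loss of a ketene, and the bulky aryl group sits one atom away from the reacting carbon.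

Step 7
Reactants: 12 methyl 4-[2,6-bis(benzyloxy)-4-methoxyphenoxy]benzoate
Product: 13 methyl 4-[3-acetyl-2,6-bis(benzyloxy)-4-methoxyphenoxy]benzoate
Conditions: AcOH, (CF3CO)2O, CH2Cl2, 0 °C to rt
Reagents that add atoms: acetic acid, CC(=O)O
Why: Friedel–Crafts acylation by acetyl trifluoroacetate formed in the flask, a Lewis-acid-free variant known for polyalkoxybenzenes that should spare benzyl ethers; only C3 (equivalent to C5) of the tetraoxygenated ring is activated, being ortho to two ether oxygens and para to a third, while the benzoate ring and the benzyl rings are far less nucleophilic.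

Step 8
Reactants: 13 methyl 4-[3-acetyl-2,6-bis(benzyloxy)-4-methoxyphenoxy]benzoate
Product: 14 methyl 4-(3-acetyl-2,6-dihydroxy-4-methoxyphenoxy)benzoate
Conditions: H2 (1 atm), 10% Pd/C, EtOAc–MeOH, rt
Reagents that add atoms: none
Why: Hydrogenolysis of aryl benzyl ethers over Pd/C, which leaves the methyl ether, aryl ketone, ester and diaryl ether untouched, so that the only free phenol ortho to the acetyl group is the one next to the diaryl ether oxygen.

Step 9
Reactants: 14 methyl 4-(3-acetyl-2,6-dihydroxy-4-methoxyphenoxy)benzoate; 15 4-methoxybenzoyl chloride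
Product: 16 methyl 4-{2,6-dihydroxy-4-methoxy-3-[3-(4-methoxyphenyl)-3-oxopropanoyl]phenoxy}benzoate
Conditions: LiN(SiMe3)2 (4.2 equiv), THF, −78 to −10 °C; 15 (1.05 equiv), −78 °C to rt; aq. HCl
Reagents that add atoms: none
Why: Claisen-type C-acylation of the polylithiated hydroxyacetophenone, whose enolate carbon is the most nucleophilic site and attacks the acid chloride to give the same 1,3-diketone as a Baker–Venkataraman rearrangement without phenol protection, while the methyl benzoate is far less electrophilic than the acid chloride at −78 °C.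

Step 10
Reactants: 16 methyl 4-{2,6-dihydroxy-4-methoxy-3-[3-(4-methoxyphenyl)-3-oxopropanoyl]phenoxy}benzoate
Product: 17 methyl 4-{[7-hydroxy-5-methoxy-2-(4-methoxyphenyl)-4-oxo-4H-chromen-8-yl]oxy}benzoate
Conditions: H2SO4 (cat.), AcOH, 95 °C
Reagents that add atoms: none
Why: Acid-catalysed cyclodehydration of a 2'-hydroxy-1,3-diketone to a flavone; the para hydroxyl cannot reach the diketone and the other ortho oxygen is a methyl ether, so the pyranone oxygen must be the one beside the diaryl ether, which fixes the 8-aryloxy pattern and excludes a Wessely–Moser interchange.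

Step 11
Reactants: 17 methyl 4-{[7-hydroxy-5-methoxy-2-(4-methoxyphenyl)-4-oxo-4H-chromen-8-yl]oxy}benzoate; 1 2',6'-dihydroxy-4'-methoxyacetophenone
Product: 18 1-(2,6-dihydroxy-4-methoxyphenyl)-3-(4-{[7-hydroxy-5-methoxy-2-(4-methoxyphenyl)-4-oxo-4H-chromen-8-yl]oxy}phenyl)propane-1,3-dione
Conditions: 1 (2 equiv), LiN(SiMe3)2 (8 equiv), THF, −78 °C to rt; aq. HCl
Reagents that add atoms: none
Why: Crossed Claisen condensation in which the enolate of polylithiated 1 attacks the non-enolisable methyl benzoate of 17 and the diketone formed is deprotonated at once, which drives the equilibrium, while 17 has no enolisable C–H and its 7-hydroxyl only becomes a spectator phenoxide.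

Step 12
Reactants: 18 1-(2,6-dihydroxy-4-methoxyphenyl)-3-(4-{[7-hydroxy-5-methoxy-2-(4-methoxyphenyl)-4-oxo-4H-chromen-8-yl]oxy}phenyl)propane-1,3-dione
Product: 19 7-hydroxy-8-[4-(5-hydroxy-7-methoxy-4-oxo-4H-chromen-2-yl)phenoxy]-5-methoxy-2-(4-methoxyphenyl)-4H-chromen-4-one
Conditions: H2SO4 (cat.), AcOH, 95 °C
Reagents that add atoms: none
Why: Acid-catalysed cyclodehydration as in step 10; the two ortho hydroxyls of the new ring A are equivalent by symmetry, so only one flavone can form, and the 5-methoxy group keeps flavone 1 locked against ring opening and reclosure.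

Step 13
Reactants: 19 7-hydroxy-8-[4-(5-hydroxy-7-methoxy-4-oxo-4H-chromen-2-yl)phenoxy]-5-methoxy-2-(4-methoxyphenyl)-4H-chromen-4-one
Product: 20 5,7-dihydroxy-8-[4-(5-hydroxy-7-methoxy-4-oxo-4H-chromen-2-yl)phenoxy]-2-(4-methoxyphenyl)-4H-chromen-4-one (CNP0124888.0)
Conditions: BCl3 (6 equiv), CH2Cl2, −78 to 0 °C; then MeOH–H2O
Reagents that add atoms: none
Why: Chelation-directed Lewis acid demethylation, the standard selective 5-O-demethylation of polymethoxyflavones: BCl3 binds between the C4 carbonyl and the peri 5-methoxy oxygen and chloride removes the methyl group, while the 4'- and 7-methyl ethers, which cannot chelate, and the diaryl ether should stay intact.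

**Compound list**

1 | 2',6'-dihydroxy-4'-methoxyacetophenone | CC(=O)c1c(O)cc(OC)cc1O | starting material
2 | 2',6'-bis(benzyloxy)-4'-methoxyacetophenone | CC(=O)c1c(OCc2ccccc2)cc(OC)cc1OCc1ccccc1 | intermediate
3 | 2,6-bis(benzyloxy)-4-methoxyphenyl acetate | CC(=O)Oc1c(OCc2ccccc2)cc(OC)cc1OCc1ccccc1 | intermediate
4 | 2,6-bis(benzyloxy)-4-methoxyphenol | Oc1c(OCc2ccccc2)cc(OC)cc1OCc1ccccc1 | intermediate
5 | trichloroethylene | ClC=C(Cl)Cl | starting material
6 | 1,3-bis(benzyloxy)-2-{[(E)-1,2-dichloroethenyl]oxy}-5-methoxybenzene | Cl/C=C(/Cl)Oc1c(OCc2ccccc2)cc(OC)cc1OCc1ccccc1 | intermediate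
7 | chloroethynyl ether, 1,3-bis(benzyloxy)-2-[(chloroethynyl)oxy]-5-methoxybenzene (formed and consumed in step 5) | ClC#COc1c(OCc2ccccc2)cc(OC)cc1OCc1ccccc1 | intermediate
8 | lithium acetylide, {[2,6-bis(benzyloxy)-4-methoxyphenoxy]ethynyl}lithium (formed and consumed in step 5) | [Li]C#COc1c(OCc2ccccc2)cc(OC)cc1OCc1ccccc1 | intermediate
9 | 1,3-bis(benzyloxy)-2-(ethynyloxy)-5-methoxybenzene | C#COc1c(OCc2ccccc2)cc(OC)cc1OCc1ccccc1 | intermediate
10 | methyl coumalate (methyl 2-oxo-2H-pyran-5-carboxylate) | COC(=O)c1ccc(=O)oc1 | starting material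
11 | bicyclic lactone, methyl 5-[2,6-bis(benzyloxy)-4-methoxyphenoxy]-3-oxo-2-oxabicyclo[2.2.2]octa-5,7-diene-7-carboxylate (racemic, formed and consumed in step 6) | COC(=O)C1=CC2C(=O)OC1C=C2Oc1c(OCc2ccccc2)cc(OC)cc1OCc1ccccc1 | intermediate
12 | methyl 4-[2,6-bis(benzyloxy)-4-methoxyphenoxy]benzoate | COC(=O)c1ccc(Oc2c(OCc3ccccc3)cc(OC)cc2OCc2ccccc2)cc1 | intermediate
13 | methyl 4-[3-acetyl-2,6-bis(benzyloxy)-4-methoxyphenoxy]benzoate | COC(=O)c1ccc(Oc2c(OCc3ccccc3)cc(OC)c(C(C)=O)c2OCc2ccccc2)cc1 | intermediate
14 | methyl 4-(3-acetyl-2,6-dihydroxy-4-methoxyphenoxy)benzoate | COC(=O)c1ccc(Oc2c(O)cc(OC)c(C(C)=O)c2O)cc1 | intermediate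
15 | 4-methoxybenzoyl chloride | COc1ccc(C(=O)Cl)cc1 | starting material
16 | methyl 4-{2,6-dihydroxy-4-methoxy-3-[3-(4-methoxyphenyl)-3-oxopropanoyl]phenoxy}benzoate | COC(=O)c1ccc(Oc2c(O)cc(OC)c(C(=O)CC(=O)c3ccc(OC)cc3)c2O)cc1 | intermediate
17 | methyl 4-{[7-hydroxy-5-methoxy-2-(4-methoxyphenyl)-4-oxo-4H-chromen-8-yl]oxy}benzoate | COC(=O)c1ccc(Oc2c(O)cc(OC)c3c(=O)cc(-c4ccc(OC)cc4)oc23)cc1 | intermediate
18 | 1-(2,6-dihydroxy-4-methoxyphenyl)-3-(4-{[7-hydroxy-5-methoxy-2-(4-methoxyphenyl)-4-oxo-4H-chromen-8-yl]oxy}phenyl)propane-1,3-dione | COc1ccc(-c2cc(=O)c3c(OC)cc(O)c(Oc4ccc(C(=O)CC(=O)c5c(O)cc(OC)cc5O)cc4)c3o2)cc1 | intermediate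
19 | 7-hydroxy-8-[4-(5-hydroxy-7-methoxy-4-oxo-4H-chromen-2-yl)phenoxy]-5-methoxy-2-(4-methoxyphenyl)-4H-chromen-4-one | COc1ccc(-c2cc(=O)c3c(OC)cc(O)c(Oc4ccc(-c5cc(=O)c6c(O)cc(OC)cc6o5)cc4)c3o2)cc1 | intermediate
20 | 5,7-dihydroxy-8-[4-(5-hydroxy-7-methoxy-4-oxo-4H-chromen-2-yl)phenoxy]-2-(4-methoxyphenyl)-4H-chromen-4-one (CNP0124888.0) | COc1ccc(-c2cc(=O)c3c(O)cc(O)c(Oc4ccc(-c5cc(=O)c6c(O)cc(OC)cc6o5)cc4)c3o2)cc1 | target

**Step count and risks**

Total steps: 13. Longest linear sequence: 13 steps (1 to 20); 5, 10, 15 and the second portion of 1 enter as bought compounds.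

Steps most likely to fail:

Step 6. The terminal ynol ether may polymerise or be hydrated by adventitious water during heating faster than it adds to the pyranone, since an aryl ynol ether is less electron-rich than an ynamine, and some meta orientation could form. The fallback gives up the de novo ring and makes the same diaryl ether by nucleophilic aromatic substitution. It sets out from phenol 4, which with methyl 4-fluorobenzoate (Cs2CO3, DMSO, 120 °C) should give 12 directly, and returns to the route at 12. No compound outside the list arises (none, F0).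

Step 7. Trifluoroacetic acid formed during the acylation may strip or shift benzyl groups on the very electron-rich ring, or acylation at the crowded position may be sluggish. The fallback installs the acetyl group by halogenation and cross-coupling and sets out from 12. N-Bromosuccinimide in MeCN at 0 °C should brominate the same activated position to give methyl 4-[2,6-bis(benzyloxy)-3-bromo-4-methoxyphenoxy]benzoate F1. Stille coupling with tributyl(1-ethoxyvinyl)stannane (PdCl2(PPh3)2, toluene, 100 °C) should give methyl 4-[2,6-bis(benzyloxy)-3-(1-ethoxyethenyl)-4-methoxyphenoxy]benzoate F2. Dilute aqueous HCl in THF then hydrolyses the enol ether to 13, where the route resumes.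

Step 11. Acyl transfer may be slow or incomplete because the polylithiated ketone aggregates, the ester partner is itself an anionic and sparingly soluble phenoxide, and proton exchange can quench the enolate. The fallback replaces the intermolecular condensation by an intramolecular acyl shift and sets out from 17. Chloromethyl methyl ether and i-Pr2NEt in CH2Cl2 should give methyl 4-{[5-methoxy-7-(methoxymethoxy)-2-(4-methoxyphenyl)-4-oxo-4H-chromen-8-yl]oxy}benzoate F3. LiOH in THF–H2O at rt should give 4-{[5-methoxy-7-(methoxymethoxy)-2-(4-methoxyphenyl)-4-oxo-4H-chromen-8-yl]oxy}benzoic acid F4. Steglich esterification with excess 1 (EDC·HCl, DMAP, CH2Cl2) should give 2-acetyl-3-hydroxy-5-methoxyphenyl 4-{[5-methoxy-7-(methoxymethoxy)-2-(4-methoxyphenyl)-4-oxo-4H-chromen-8-yl]oxy}benzoate F5. Baker–Venkataraman rearrangement (KOH, pyridine, 50 °C) should give 1-(2,6-dihydroxy-4-methoxyphenyl)-3-(4-{[5-methoxy-7-(methoxymethoxy)-2-(4-methoxyphenyl)-4-oxo-4H-chromen-8-yl]oxy}phenyl)propane-1,3-dione F6. H2SO4 in AcOH at 95 °C then closes ring C and removes the methoxymethyl group, giving 19, so steps 11 and 12 are bypassed and the route resumes at 19.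

**Further compounds**

F0 | step 6 | none | none
F1 | step 7 | methyl 4-[2,6-bis(benzyloxy)-3-bromo-4-methoxyphenoxy]benzoate | COC(=O)c1ccc(Oc2c(OCc3ccccc3)cc(OC)c(Br)c2OCc2ccccc2)cc1
F2 | step 7 | methyl 4-[2,6-bis(benzyloxy)-3-(1-ethoxyethenyl)-4-methoxyphenoxy]benzoate | COC(=O)c1ccc(Oc2c(OCc3ccccc3)cc(OC)c(C(=C)OCC)c2OCc2ccccc2)cc1
F3 | step 11 | methyl 4-{[5-methoxy-7-(methoxymethoxy)-2-(4-methoxyphenyl)-4-oxo-4H-chromen-8-yl]oxy}benzoate | COCOc1cc(OC)c2c(=O)cc(-c3ccc(OC)cc3)oc2c1Oc1ccc(C(=O)OC)cc1
F4 | step 11 | 4-{[5-methoxy-7-(methoxymethoxy)-2-(4-methoxyphenyl)-4-oxo-4H-chromen-8-yl]oxy}benzoic acid | COCOc1cc(OC)c2c(=O)cc(-c3ccc(OC)cc3)oc2c1Oc1ccc(C(=O)O)cc1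
F5 | step 11 | 2-acetyl-3-hydroxy-5-methoxyphenyl 4-{[5-methoxy-7-(methoxymethoxy)-2-(4-methoxyphenyl)-4-oxo-4H-chromen-8-yl]oxy}benzoate | COCOc1cc(OC)c2c(=O)cc(-c3ccc(OC)cc3)oc2c1Oc1ccc(C(=O)Oc2cc(OC)cc(O)c2C(C)=O)cc1
F6 | step 11 | 1-(2,6-dihydroxy-4-methoxyphenyl)-3-(4-{[5-methoxy-7-(methoxymethoxy)-2-(4-methoxyphenyl)-4-oxo-4H-chromen-8-yl]oxy}phenyl)propane-1,3-dione | COCOc1cc(OC)c2c(=O)cc(-c3ccc(OC)cc3)oc2c1Oc1ccc(C(=O)CC(=O)c2c(O)cc(OC)cc2O)cc1
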